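| setting | elm | cedar | flask |
|---|---|---|---|
| starting material | 0.40 M | 0.60 M | 0.40 M |
| partner | 1.1 equiv | 1.1 equiv | 1.10 equiv |
| remark | the very flask that is asked about, followed so far | run made earlier |  |
| time |  |  | 6.0 min |

- elm (time / s: target / %): 10.0: 2.5; 25.0: 8.8; 50.0: 14.4; 80.0: 18.4
- cedar (time / min: target / %): 1.50: 24.2; 3.00: 39.5; 5.00: 51.6; 6.00: 54.1

(each reading ± 1 percentage point)

- amount of target in percent of the starting material charged, at 40 s, 2.0 min and 6.0 min

- a reading or a percentage of target counts all its forms, free or not

Over its first 80.0 s the elm flask, at 0.40 M starting material, made 18.4 % of target, and over its first 1.50 min the cedar flask, at 0.60 M, made 24.2 %. I divided each yield by its time, then elm's rate by cedar's, and called the quotient the rate ratio, 0.855. It is a reading, with a scatter of 1 percentage point on each yield behind it. I assumed that elm gains this fraction of what cedar gains at every moment. The summed gains then stand in the same ratio, time drops out, and no integration is needed: elm's percent at any clock time is the ratio times cedar's.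

I went to 2.0 min by two ways. Prolonging elm's own slope from 50.0 s to 80.0 s gave 23.7 %. The ratio times cedar's interpolated percent gave 25.1 %. They lay 1.4 points apart. Both lean on elm's 18.4 %, so this was a partial check, but the onward climb came from elm in the first way and from cedar in the second, and I took a value near the two at 2.0 min.

At 6.0 min they parted: the line gave 55.7 %, the ratio 46.3 %. The line was the cheat. It climbed above cedar's 54.1 % although elm had read slower, and cedar's readings put its rate on the last stretch 6.45 times below that of its first. So I committed to 46.3 % at 6.0 min, and at 40 s to a value between elm's 8.8 % and 14.4 %.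

The forecast gave 12.2 %, 21.8 % and 26 %, on this ground: “The flask matches elm, so I extrapolate elm.” Its last value stands well below mine.

The elm flask gave 10.9 %, 26.5 % and 48.7 %.

    partner → decomposed reagent (k = 0.00310 s⁻¹)
    crystals ⇌ target, rate k2*(cs2 - [target]) while solid is left; crystals form when [target] > cs2 (solubility = 0.180 M, k = 0.0250 s⁻¹)
    starting material + partner → target, rate k3*[starting material]*[partner]^0.5 (k = 0.00460 M⁻⁰·⁵ s⁻¹)
    starting material → decomposition product (k = 5.20 × 10⁻⁶ s⁻¹)

At 6.00 min partner stood at 10.1 % of its own charge beside 51.1 % of starting material, so partner, charged at 1.10 equiv, had become the limiting reagent. Multiplied by cedar's 39.5 % at 3.00 min, the rate ratio 0.855 gives 33.8 %, and the elm flask held 34.7 % of target at 3.00 min.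

The numbers in the tables were computed with made-up constants; scatter was added.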